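**Retrosynthetic overview**

- Target ⇐ silyl removal after a ligand-controlled CuH 1,4-reduction of a 4-(1-hydroxyalkyl)furan-2(5H)-one; the reduction sets the lactone C4.
- Key bond (carbinol carbon to lactone C4): Ni/Cr coupling of a (Z)-β,γ-unsaturated aldehyde with 4-bromofuran-2(5H)-one. The butenolide β-carbon, normally an acceptor, reacts as an alkenylchromium nucleophile (β-acylvinyl anion, d3) with the aldehyde carbon, and the chromium ligand sets the carbinol.
- Aldehyde ⇐ Z-selective Wittig reaction of an α-silyloxy ketone with a three-carbon ylide, then desilylation and oxidation.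
- Ketone ⇐ Carroll rearrangement of a tertiary allylic alcohol (makes the bond to the side chain and the tetrasubstituted ring olefin) ⇐ cis-fused exocyclic enone ⇐ cuprate addition and methylenation of an enantioenriched octalone.
- Rings: no ring is closed in the route. Rings A and B both come from 6-methoxy-1-tetralone (ring A is gem-dimethylated; ring B is unmasked by Birch reduction and asymmetric isomerisation; the cis fusion comes from the cuprate step). The lactone ring arrives preformed in the bromobutenolide.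

Assumption: the target SMILES is read as written (cis-fused decalin 4aR,8aS; carbinol 1R; lactone 4S; olefin 3Z); for the ligand-controlled steps 3, 13 and 14 the ligand antipode named is taken to give the drawn configuration, and its mirror image is used if a test run shows the opposite sense.

**Step 1**
Reactants: 1 6-methoxy-3,4-dihydronaphthalen-1(2H)-one
Product: 2 6-methoxy-1,1-dimethyl-1,2,3,4-tetrahydronaphthalene
Conditions: Me2Zn, TiCl4, CH2Cl2, −30 °C to rt
Reagents that add atoms: dimethylzinc, C[Zn]C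
Why: Reetz geminal dimethylation, in which Me2TiCl2 formed in the flask adds to the ketone and the benzylic titanium alkoxide, stabilised by the para-methoxy group, ionises and takes up the second methyl; no stereocentre is formed.

**Step 2**
Reactants: 2 6-methoxy-1,1-dimethyl-1,2,3,4-tetrahydronaphthalene
Product: 4 5,5-dimethyl-3,4,5,6,7,8-hexahydronaphthalen-2(1H)-one, via Birch enol ether 3 (not isolated)
Conditions: Li, NH3 (l), THF, t-BuOH, −33 °C; then (CO2H)2, MeOH/H2O, rt
Reagents that add atoms: water, O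
Why: Birch reduction protonates the two unsubstituted para positions of the anisole ring, leaving the enol ether and the ring-fusion olefin, and mild oxalic acid hydrolysis unmasks the ketone without moving the β,γ double bond into conjugation; no stereocentre is formed.

**Step 3**
Reactants: 4 5,5-dimethyl-3,4,5,6,7,8-hexahydronaphthalen-2(1H)-one
Product: 5 (4aR)-5,5-dimethyl-4,4a,5,6,7,8-hexahydronaphthalen-2(3H)-one
Conditions: 9-amino-9-deoxy-epi-quinine (10 mol %), Cl3CCO2H (20 mol %), toluene, 0 °C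
Reagents that add atoms: none
Why: Proposed new method: the primary amine condenses with the ketone, α-deprotonation gives a dienamine, and the protonated quinuclidine delivers a proton to one face of the γ-carbon (C4a) before iminium hydrolysis, which sets 4aR with the conjugated enone as the thermodynamic sink; the closest known reaction type is the cinchona primary-amine-catalysed enantioselective isomerisation of β,γ- to α,β-unsaturated cyclohexenones, extended here to a ring-fusion tetrasubstituted olefin.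

**Step 4**
Reactants: 5 (4aR)-5,5-dimethyl-4,4a,5,6,7,8-hexahydronaphthalen-2(3H)-one
Product: 9 (4aR,8aS)-5,5,8a-trimethyl-1-methylideneoctahydronaphthalen-2(1H)-one, via lithium enolate 6 (not isolated), via Mannich base 7 (not isolated), via ammonium iodide 8 (not isolated)
Conditions: Me2CuLi (from MeLi, CuI), Et2O, 0 °C; then CH2=NMe2 iodide, THF, −78 °C to rt; then MeI, MeOH, rt; then aq. NaHCO3, CH2Cl2
Reagents that add atoms: lithium dimethylcuprate, [Li+].C[Cu-]C; dimethyl(methylidene)ammonium iodide, C[N+](C)=C.[I-]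
Why: Cuprate conjugate addition occurs axially, anti to the pseudo-axial C4a–C5 bond of the enone conformer that avoids allylic strain with the gem-dimethyl carbon, so the new 8a-methyl is cis to H-4a (8aS), and the regiodefined enolate is trapped in a Mannich reaction whose quaternised amine eliminates to the exocyclic enone.

**Step 5**
Reactants: 9 (4aR,8aS)-5,5,8a-trimethyl-1-methylideneoctahydronaphthalen-2(1H)-one
Product: 10 (4aR,8aS)-2,5,5,8a-tetramethyl-1-methylidenedecahydronaphthalen-2-ol (both C2 epimers)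
Conditions: MeLi, CeCl3, THF, −78 °C; H2O
Reagents that add atoms: methyllithium, [Li]C
Why: Cerium-mediated 1,2-addition to the enone carbonyl avoids enolisation and conjugate addition, and the new carbinol centre may be a mixture because it becomes sp2 in step 8.

**Step 6**
Reactants: 11 methyl 2-hydroxyacetate
Product: 12 methyl 2-[(triisopropylsilyl)oxy]acetate
Conditions: TIPSCl, imidazole, DMF, rt
Reagents that add atoms: chlorotriisopropylsilane, CC(C)[Si](Cl)(C(C)C)C(C)C
Why: Imidazole-promoted silyl ether formation on the only hydroxyl group; no stereocentre.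

**Step 7**
Reactants: 12 methyl 2-[(triisopropylsilyl)oxy]acetate; 13 tert-butyl acetate
Product: 15 tert-butyl 3-oxo-4-[(triisopropylsilyl)oxy]butanoate, via lithium ester enolate 14 (not isolated)
Conditions: LiN(iPr)2 (2.2 equiv), THF, −78 °C; then 12, −78 to 0 °C; aq. HCl
Reagents that add atoms: none
Why: Crossed Claisen condensation in which the non-self-condensing lithium enolate of tert-butyl acetate acylates on the methyl ester and the product is held as its enolate until the acid quench; no stereocentre.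

**Step 8**
Reactants: 10 (4aR,8aS)-2,5,5,8a-tetramethyl-1-methylidenedecahydronaphthalen-2-ol; 15 tert-butyl 3-oxo-4-[(triisopropylsilyl)oxy]butanoate
Product: 18 4-[(4aR,8aS)-2,5,5,8a-tetramethyl-3,4,4a,5,6,7,8,8a-octahydronaphthalen-1-yl]-1-[(triisopropylsilyl)oxy]butan-2-one, via allyl ketoester 16 (not isolated), via ketoacid 17 (not isolated)
Conditions: xylene, 140 °C (t-BuOH distilled off), Al(OiPr)3 (10 mol %)
Reagents that add atoms: none
Why: Carroll rearrangement, in which acylketene transfer esterifies the tertiary allylic alcohol, the enol of the allyl β-keto ester undergoes a [3,3] shift that bonds its α-carbon to the exocyclic methylene and moves the double bond into the ring as the tetrasubstituted olefin, and the β-keto acid loses CO2; the ring stereocentres are untouched.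

**Step 9**
Reactants: 19 (3-bromopropoxy)(tert-butyl)dimethylsilane
Product: 20 {3-[(tert-butyldimethylsilyl)oxy]propyl}triphenylphosphonium bromide
Conditions: PPh3, MeCN, 80 °C
Reagents that add atoms: triphenylphosphine, c1ccc(cc1)P(c1ccccc1)c1ccccc1
Why: SN2 quaternisation of triphenylphosphine by the primary bromide (phosphonium salt formation); no stereocentre.

**Step 10**
Reactants: 18 4-[(4aR,8aS)-2,5,5,8a-tetramethyl-3,4,4a,5,6,7,8,8a-octahydronaphthalen-1-yl]-1-[(triisopropylsilyl)oxy]butan-2-one; 20 {3-[(tert-butyldimethylsilyl)oxy]propyl}triphenylphosphonium bromide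
Product: 22 (3Z)-1-[(tert-butyldimethylsilyl)oxy]-4-{[(triisopropylsilyl)oxy]methyl}-6-[(4aR,8aS)-2,5,5,8a-tetramethyl-3,4,4a,5,6,7,8,8a-octahydronaphthalen-1-yl]hex-3-ene, via phosphorus ylide 21 (not isolated)
Conditions: KN(SiMe3)2, THF, −78 °C; then 18, −78 °C to rt
Reagents that add atoms: none
Why: Wittig olefination of an α-silyloxy ketone with a salt-free non-stabilised ylide (Still's Z-selective variant for trisubstituted allylic ethers) places the oxygen-bearing CH2 cis to the new chain, which gives the 3Z olefin.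

**Step 11**
Reactants: 22 (3Z)-1-[(tert-butyldimethylsilyl)oxy]-4-{[(triisopropylsilyl)oxy]methyl}-6-[(4aR,8aS)-2,5,5,8a-tetramethyl-3,4,4a,5,6,7,8,8a-octahydronaphthalen-1-yl]hex-3-ene
Product: 23 (3Z)-4-{[(triisopropylsilyl)oxy]methyl}-6-[(4aR,8aS)-2,5,5,8a-tetramethyl-3,4,4a,5,6,7,8,8a-octahydronaphthalen-1-yl]hex-3-en-1-ol
Conditions: PPTS, EtOH, rt
Reagents that add atoms: none
Why: Acid-catalysed ethanolysis removes the less hindered primary tert-butyldimethylsilyl ether far faster than the triisopropylsilyl ether (selective desilylation), leaving olefin geometry and stereocentres untouched.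

**Step 12**
Reactants: 23 (3Z)-4-{[(triisopropylsilyl)oxy]methyl}-6-[(4aR,8aS)-2,5,5,8a-tetramethyl-3,4,4a,5,6,7,8,8a-octahydronaphthalen-1-yl]hex-3-en-1-ol
Product: 24 (3Z)-4-{[(triisopropylsilyl)oxy]methyl}-6-[(4aR,8aS)-2,5,5,8a-tetramethyl-3,4,4a,5,6,7,8,8a-octahydronaphthalen-1-yl]hex-3-enal
Conditions: Dess–Martin periodinane, pyridine, CH2Cl2, 0 °C; used at once
Reagents that add atoms: none
Why: Buffered Dess–Martin oxidation gives the β,γ-unsaturated aldehyde under neutral conditions, so the Z olefin does not move into conjugation.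

**Step 13**
Reactants: 24 (3Z)-4-{[(triisopropylsilyl)oxy]methyl}-6-[(4aR,8aS)-2,5,5,8a-tetramethyl-3,4,4a,5,6,7,8,8a-octahydronaphthalen-1-yl]hex-3-enal; 25 4-bromofuran-2(5H)-one
Product: 26 4-[(1R,3Z)-1-hydroxy-4-{[(triisopropylsilyl)oxy]methyl}-6-[(4aR,8aS)-2,5,5,8a-tetramethyl-3,4,4a,5,6,7,8,8a-octahydronaphthalen-1-yl]hex-3-en-1-yl]furan-2(5H)-one
Conditions: CrCl2, NiCl2 (2 mol %), (S)-N-[2-(4-isopropyl-4,5-dihydrooxazol-2-yl)-6-methylphenyl]methanesulfonamide, Et3N, THF, rt; aq. work-up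
Reagents that add atoms: none
Why: Proposed new method: nickel inserts into the C4–Br bond of the butenolide and hands the alkenyl group to chromium, which turns the normally electrophilic β-carbon into a non-basic alkenylchromium nucleophile (a β-acylvinyl anion, d3 reversed-polarity synthon) that adds to the aldehyde without enolising it, while the chiral sulfonamide on chromium directs attack to the Si face to set C1 of the side chain as R; the closest known reaction type is the Nozaki–Hiyama–Kishi coupling of (Z)-β-iodoacrylates and β-halo enones with aldehydes.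

**Step 14**
Reactants: 26 4-[(1R,3Z)-1-hydroxy-4-{[(triisopropylsilyl)oxy]methyl}-6-[(4aR,8aS)-2,5,5,8a-tetramethyl-3,4,4a,5,6,7,8,8a-octahydronaphthalen-1-yl]hex-3-en-1-yl]furan-2(5H)-one
Product: 29 (4S)-4-[(1R,3Z)-1-hydroxy-4-(hydroxymethyl)-6-[(4aR,8aS)-2,5,5,8a-tetramethyl-3,4,4a,5,6,7,8,8a-octahydronaphthalen-1-yl]hex-3-en-1-yl]dihydrofuran-2(3H)-one, via silyl ether 27 (not isolated), via lactone silyl ether 28 (not isolated)
Conditions: Cu(OAc)2 (5 mol %), (R)-p-tol-BINAP (5 mol %), (EtO)2MeSiH, t-BuOH, toluene, 0 °C; then HF·pyridine, THF/pyridine, 0 °C to rt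
Reagents that add atoms: none
Why: Asymmetric CuH conjugate reduction (Buchwald type for β-substituted butenolides), in which the catalyst first silylates the carbinol and then delivers hydride only to the β-carbon of the butenolide, on the Re face under bisphosphine control to set 4S, and base-free HF·pyridine then removes both silyl groups so the lactone cannot migrate to the secondary oxygen.

**Compound list**

1 | 6-methoxy-3,4-dihydronaphthalen-1(2H)-one | COc1ccc2C(=O)CCCc2c1 | starting material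
2 | 6-methoxy-1,1-dimethyl-1,2,3,4-tetrahydronaphthalene | COc1ccc2c(c1)CCCC2(C)C | intermediate
3 | 6-methoxy-1,1-dimethyl-1,2,3,4,5,8-hexahydronaphthalene | COC1=CCC2=C(C1)CCCC2(C)C | intermediate (not isolated)
4 | 5,5-dimethyl-3,4,5,6,7,8-hexahydronaphthalen-2(1H)-one | O=C1CC2=C(CC1)C(C)(C)CCC2 | intermediate
5 | (4aR)-5,5-dimethyl-4,4a,5,6,7,8-hexahydronaphthalen-2(3H)-one | O=C1C=C2CCCC(C)(C)[C@H]2CC1 | intermediate
6 | lithium (4aR,8aS)-5,5,8a-trimethyl-3,4,4a,5,6,7,8,8a-octahydronaphthalen-2-olate | [Li+].[O-]C1=C[C@@]2(C)CCCC(C)(C)[C@H]2CC1 | intermediate (not isolated)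
7 | (4aR,8aS)-1-[(dimethylamino)methyl]-5,5,8a-trimethyloctahydronaphthalen-2(1H)-one (C1 epimers) | O=C1C(CN(C)C)[C@@]2(C)CCCC(C)(C)[C@H]2CC1 | intermediate (not isolated)
8 | N,N,N-trimethyl-1-[(4aR,8aS)-5,5,8a-trimethyl-2-oxodecahydronaphthalen-1-yl]methanaminium iodide | O=C1C(C[N+](C)(C)C)[C@@]2(C)CCCC(C)(C)[C@H]2CC1.[I-] | intermediate (not isolated)
9 | (4aR,8aS)-5,5,8a-trimethyl-1-methylideneoctahydronaphthalen-2(1H)-one | O=C1C(=C)[C@@]2(C)CCCC(C)(C)[C@H]2CC1 | intermediate
10 | (4aR,8aS)-2,5,5,8a-tetramethyl-1-methylidenedecahydronaphthalen-2-ol (both C2 epimers) | CC1(O)C(=C)[C@@]2(C)CCCC(C)(C)[C@H]2CC1 | intermediate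
11 | methyl 2-hydroxyacetate | COC(=O)CO | starting material
12 | methyl 2-[(triisopropylsilyl)oxy]acetate | COC(=O)CO[Si](C(C)C)(C(C)C)C(C)C | intermediate
13 | tert-butyl acetate | CC(=O)OC(C)(C)C | starting material
14 | lithium 1-tert-butoxyethenolate | [Li+].[O-]C(=C)OC(C)(C)C | intermediate (not isolated)
15 | tert-butyl 3-oxo-4-[(triisopropylsilyl)oxy]butanoate | CC(C)(C)OC(=O)CC(=O)CO[Si](C(C)C)(C(C)C)C(C)C | intermediate
16 | (4aR,8aS)-2,5,5,8a-tetramethyl-1-methylidenedecahydronaphthalen-2-yl 3-oxo-4-[(triisopropylsilyl)oxy]butanoate | CC1(OC(=O)CC(=O)CO[Si](C(C)C)(C(C)C)C(C)C)C(=C)[C@@]2(C)CCCC(C)(C)[C@H]2CC1 | intermediate (not isolated)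
17 | 3-oxo-2-{[(4aR,8aS)-2,5,5,8a-tetramethyl-3,4,4a,5,6,7,8,8a-octahydronaphthalen-1-yl]methyl}-4-[(triisopropylsilyl)oxy]butanoic acid | CC1=C(CC(C(=O)O)C(=O)CO[Si](C(C)C)(C(C)C)C(C)C)[C@@]2(C)CCCC(C)(C)[C@H]2CC1 | intermediate (not isolated)
18 | 4-[(4aR,8aS)-2,5,5,8a-tetramethyl-3,4,4a,5,6,7,8,8a-octahydronaphthalen-1-yl]-1-[(triisopropylsilyl)oxy]butan-2-one | CC1=C(CCC(=O)CO[Si](C(C)C)(C(C)C)C(C)C)[C@@]2(C)CCCC(C)(C)[C@H]2CC1 | intermediate
19 | (3-bromopropoxy)(tert-butyl)dimethylsilane | BrCCCO[Si](C)(C)C(C)(C)C | starting material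
20 | {3-[(tert-butyldimethylsilyl)oxy]propyl}triphenylphosphonium bromide | CC(C)(C)[Si](C)(C)OCCC[P+](c1ccccc1)(c1ccccc1)c1ccccc1.[Br-] | intermediate
21 | {3-[(tert-butyldimethylsilyl)oxy]propylidene}triphenylphosphorane | CC(C)(C)[Si](C)(C)OCCC=P(c1ccccc1)(c1ccccc1)c1ccccc1 | intermediate (not isolated)
22 | (3Z)-1-[(tert-butyldimethylsilyl)oxy]-4-{[(triisopropylsilyl)oxy]methyl}-6-[(4aR,8aS)-2,5,5,8a-tetramethyl-3,4,4a,5,6,7,8,8a-octahydronaphthalen-1-yl]hex-3-ene | CC1=C(CC/C(=C/CCO[Si](C)(C)C(C)(C)C)CO[Si](C(C)C)(C(C)C)C(C)C)[C@@]2(C)CCCC(C)(C)[C@H]2CC1 | intermediate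
23 | (3Z)-4-{[(triisopropylsilyl)oxy]methyl}-6-[(4aR,8aS)-2,5,5,8a-tetramethyl-3,4,4a,5,6,7,8,8a-octahydronaphthalen-1-yl]hex-3-en-1-ol | CC1=C(CC/C(=C/CCO)CO[Si](C(C)C)(C(C)C)C(C)C)[C@@]2(C)CCCC(C)(C)[C@H]2CC1 | intermediate
24 | (3Z)-4-{[(triisopropylsilyl)oxy]methyl}-6-[(4aR,8aS)-2,5,5,8a-tetramethyl-3,4,4a,5,6,7,8,8a-octahydronaphthalen-1-yl]hex-3-enal | CC1=C(CC/C(=C/CC=O)CO[Si](C(C)C)(C(C)C)C(C)C)[C@@]2(C)CCCC(C)(C)[C@H]2CC1 | intermediate
25 | 4-bromofuran-2(5H)-one | BrC1=CC(=O)OC1 | starting material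
26 | 4-[(1R,3Z)-1-hydroxy-4-{[(triisopropylsilyl)oxy]methyl}-6-[(4aR,8aS)-2,5,5,8a-tetramethyl-3,4,4a,5,6,7,8,8a-octahydronaphthalen-1-yl]hex-3-en-1-yl]furan-2(5H)-one | CC1=C(CC/C(=C/C[C@@H](O)C3=CC(=O)OC3)CO[Si](C(C)C)(C(C)C)C(C)C)[C@@]2(C)CCCC(C)(C)[C@H]2CC1 | intermediate
27 | 4-[(1R,3Z)-1-[(diethoxymethylsilyl)oxy]-4-{[(triisopropylsilyl)oxy]methyl}-6-[(4aR,8aS)-2,5,5,8a-tetramethyl-3,4,4a,5,6,7,8,8a-octahydronaphthalen-1-yl]hex-3-en-1-yl]furan-2(5H)-one | CC1=C(CC/C(=C/C[C@@H](O[Si](C)(OCC)OCC)C3=CC(=O)OC3)CO[Si](C(C)C)(C(C)C)C(C)C)[C@@]2(C)CCCC(C)(C)[C@H]2CC1 | intermediate (not isolated)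
28 | (4S)-4-[(1R,3Z)-1-[(diethoxymethylsilyl)oxy]-4-{[(triisopropylsilyl)oxy]methyl}-6-[(4aR,8aS)-2,5,5,8a-tetramethyl-3,4,4a,5,6,7,8,8a-octahydronaphthalen-1-yl]hex-3-en-1-yl]dihydrofuran-2(3H)-one | CC1=C(CC/C(=C/C[C@@H](O[Si](C)(OCC)OCC)[C@@H]3COC(=O)C3)CO[Si](C(C)C)(C(C)C)C(C)C)[C@@]2(C)CCCC(C)(C)[C@H]2CC1 | intermediate (not isolated)
29 | (4S)-4-[(1R,3Z)-1-hydroxy-4-(hydroxymethyl)-6-[(4aR,8aS)-2,5,5,8a-tetramethyl-3,4,4a,5,6,7,8,8a-octahydronaphthalen-1-yl]hex-3-en-1-yl]dihydrofuran-2(3H)-one | CC1=C(CC/C(=C/C[C@@H](O)[C@@H]2COC(=O)C2)CO)[C@@]2(C)CCCC(C)(C)[C@H]2CC1 | target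

**Step count and risk**

Total step count: 14. Longest linear sequence: 11 steps (1, 2, 3, 4, 5, 8, 10, 11, 12, 13, 14).

The three steps most likely to fail are 3, 13 and 14.

Step 3 may give low enantiomeric excess or stall, because the γ-carbon that is protonated sits between two fully substituted carbons. The fallback sets out from 4: isomerise it with p-TsOH in toluene to racemic 5,5-dimethyl-4,4a,5,6,7,8-hexahydronaphthalen-2(3H)-one F1, add lithiated (S)-N,S-dimethyl-S-phenylsulfoximine to the carbonyl, and separate by chromatography the diastereomer (4aR)-5,5-dimethyl-2-{[(S)-N-methyl-S-phenylsulfonimidoyl]methyl}-2,3,4,4a,5,6,7,8-octahydronaphthalen-2-ol F2. Heating F2 in toluene expels the sulfoximine and returns the enantiopure enone, which comes back to the route at 5.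

Step 13 may fail if the bromobutenolide homocouples or the aldehyde isomerises before the chromium reagent forms. The fallback sets out from 25 and brings the butenolide in as a lithiated silyloxyfuran:
- Silylate 25 (TIPSOTf, Et3N) to 4-bromo-2-[(triisopropylsilyl)oxy]furan F3.
- Exchange bromine for lithium with n-BuLi at −78 °C to give 4-lithio-2-[(triisopropylsilyl)oxy]furan F4.
- Add aldehyde 24 to give the lithium alkoxide of the silyloxyfuryl carbinol F5; work-up with dilute HCl unmasks the butenolide carbinol epimeric at the carbinol carbon F6.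
- Oxidise with Dess–Martin periodinane to the 4-acylfuran-2(5H)-one F7 and reduce at once with (S)-Me-CBS oxazaborolidine and catecholborane, which comes back to the route at 26.

Step 14 may give poor selectivity at lactone C4 if the adjacent carbinol centre overrides the ligand. The fallback sets out from 26 and uses the free hydroxyl to direct a homogeneous hydrogenation with [Rh(nbd)(dppb)]BF4 under H2 in CH2Cl2. By the allylic-strain model for 2-(1-hydroxyalkyl)alkenes this gives the (4S)-lactone triisopropylsilyl ether F8. HF·pyridine then comes back to the route at 29. The risk to watch here is reduction of the side-chain trisubstituted olefin.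

**Further compounds**

F1 | step 3 | racemic 5,5-dimethyl-4,4a,5,6,7,8-hexahydronaphthalen-2(3H)-one | O=C1C=C2CCCC(C)(C)C2CC1
F2 | step 3 | (4aR)-5,5-dimethyl-2-{[(S)-N-methyl-S-phenylsulfonimidoyl]methyl}-2,3,4,4a,5,6,7,8-octahydronaphthalen-2-ol | CN=[S@@](CC1(O)C=C2CCCC(C)(C)[C@H]2CC1)(=O)c1ccccc1
F3 | step 13 | 4-bromo-2-[(triisopropylsilyl)oxy]furan | CC(C)[Si](Oc1cc(Br)co1)(C(C)C)C(C)C
F4 | step 13 | 4-lithio-2-[(triisopropylsilyl)oxy]furan | [Li]c1coc(O[Si](C(C)C)(C(C)C)C(C)C)c1
F5 | step 13 | lithium alkoxide of the silyloxyfuryl carbinol | CC1=C(CC/C(=C/CC([O-])c3coc(O[Si](C(C)C)(C(C)C)C(C)C)c3)CO[Si](C(C)C)(C(C)C)C(C)C)[C@@]2(C)CCCC(C)(C)[C@H]2CC1.[Li+]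
F6 | step 13 | butenolide carbinol epimeric at the carbinol carbon | CC1=C(CC/C(=C/CC(O)C3=CC(=O)OC3)CO[Si](C(C)C)(C(C)C)C(C)C)[C@@]2(C)CCCC(C)(C)[C@H]2CC1
F7 | step 13 | 4-acylfuran-2(5H)-one | CC1=C(CC/C(=C/CC(=O)C3=CC(=O)OC3)CO[Si](C(C)C)(C(C)C)C(C)C)[C@@]2(C)CCCC(C)(C)[C@H]2CC1
F8 | step 14 | (4S)-lactone triisopropylsilyl ether | CC1=C(CC/C(=C/C[C@@H](O)[C@@H]3COC(=O)C3)CO[Si](C(C)C)(C(C)C)C(C)C)[C@@]2(C)CCCC(C)(C)[C@H]2CC1
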